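Atom numbers follow the isochromene core of the target (C1, O2, C3, C4, C4a, C5–C8, C8a). Retrosynthetic cuts, in order: O2–C3 (oxa-Michael closure of the pyran ring), then C6–C7 and C8–C8a together (retro-Diels–Alder), then C4a–C4 (Sonogashira).
Enabling feature: in the carbocycle C4a–C5–C6–C7–C8–C8a the C4a=C5 alkene lies between the oxygen-bearing C6 and the quaternary C8a, whose one-carbon arm C1 can be raised to a carbonyl. C6–O–C1(=O)–C8a is then the lactone bridge of a 2-pyrone adduct, the acetyl group on C8a is the activating 3-acyl group of that pyrone, and the cis C7/C8 diol is a Z-enediol.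
Forward: (S)-2-methylbutan-1-ol gives the dienyne arm; a 3-acetyl-5-chloro-4-hydroxy-2-pyrone is made by acetoacetylation and Dieckmann closure and coupled to the arm. An inverse-demand Diels–Alder reaction with a Z-enediol acetate/silyl ether then builds the carbocycle as a bridged lactone (a temporary ring).
Hydride opens the bridge to the C1 and C6 alcohols, C6 is oxidised, the pyran ring closes by 6-endo attack of the C1 hydroxyl on C3, and two silyl groups are removed (one is a temporary enol-silane mask of the acetyl group).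
Stereochemistry: the side-chain centre is bought; C8a is set by a chiral copper–bis(oxazoline) catalyst, and C7 and C8 are relayed in the same event (cis-diol from the Z-alkene, cis to acetyl from the endo approach).

Key step: step 9

Remark: the sense of induction of the copper–bis(oxazoline) catalyst in step 9 is assigned by analogy; the route is written for the ligand enantiomer that gives the C8a configuration of the target.

Step 1
Reactants: 1 (S)-2-methylbutan-1-ol; 2 2-(triphenyl-λ5-phosphanylidene)propanal
Product: 4 (2E,4S)-2,4-dimethylhex-2-enal, via (S)-2-methylbutanal 3 (not isolated)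
Conditions: TEMPO (10 mol %), PhI(OAc)2, CH2Cl2, rt; then 2, 40 °C
Reagents that add atoms: none
Why: Oxoammonium-mediated oxidation gives the epimerisable α-branched aldehyde under non-basic conditions and the stabilised formyl ylide converts it in the same flask into the E-enal (Wittig reaction of a stabilised ylide), so the stereocentre bought with 1 is carried over unchanged.

Step 2
Reactants: 4 (2E,4S)-2,4-dimethylhex-2-enal; 5 diethyl [3-(trimethylsilyl)prop-2-yn-1-yl]phosphonate
Product: 6 trimethyl[(3E,5E,7S)-5,7-dimethylnona-3,5-dien-1-yn-1-yl]silane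
Conditions: LiN(SiMe3)2, THF, −78 → 0 °C
Reagents that add atoms: none
Why: Horner–Wadsworth–Emmons olefination of the enal with the lithiated propargylic phosphonate should give the conjugated enyne with the E geometry that is normal for stabilised phosphonate carbanions.

Step 3
Reactants: 6 trimethyl[(3E,5E,7S)-5,7-dimethylnona-3,5-dien-1-yn-1-yl]silane
Product: 7 (3E,5E,7S)-5,7-dimethylnona-3,5-dien-1-yne
Conditions: K2CO3 (0.2 equiv), MeOH, 0 °C → rt
Reagents that add atoms: none
Why: Base-catalysed methanolysis of the alkynyl–silicon bond (protiodesilylation) frees the terminal alkyne without touching the diene or the stereocentre.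

Step 4
Reactants: 8 ethyl 2-chloro-3-oxopropanoate; 9 2,2,6-trimethyl-4H-1,3-dioxin-4-one
Product: 11 3-acetyl-5-chloro-4-hydroxy-2H-pyran-2-one, via enol acetoacetate 10 (not isolated)
Conditions: toluene, 110 °C (acetone distilled off); then NaH, THF, 0 °C → rt; aq. HCl
Reagents that add atoms: none
Why: Thermal cycloreversion of 9 gives acetylketene, which acylates the hydrogen-bonded enol oxygen of 8, and deprotonation of the resulting acetoacetate then drives a Dieckmann closure (Lacey–Dieckmann type) onto the cis ester to give the strongly acidic 3-acyl-4-hydroxy-2-pyrone.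

Step 5
Reactants: 11 3-acetyl-5-chloro-4-hydroxy-2H-pyran-2-one
Product: 12 3-acetyl-5-chloro-2-oxo-2H-pyran-4-yl 4-methylbenzenesulfonate
Conditions: TsCl, Et3N, CH2Cl2, 0 °C
Reagents that add atoms: 4-methylbenzenesulfonyl chloride, Cc1ccc(cc1)S(Cl)(=O)=O
Why: O-Sulfonylation of the vinylogous acid at the ring oxygen on C4 keeps the 2-pyrone intact and turns that position into a leaving group for cross-coupling.

Step 6
Reactants: 12 3-acetyl-5-chloro-2-oxo-2H-pyran-4-yl 4-methylbenzenesulfonate; 7 (3E,5E,7S)-5,7-dimethylnona-3,5-dien-1-yne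
Product: 13 3-acetyl-5-chloro-4-[(3E,5E,7S)-5,7-dimethylnona-3,5-dien-1-yn-1-yl]-2H-pyran-2-one
Conditions: PdCl2(PPh3)2 (5 mol %), CuI (10 mol %), iPr2NEt, MeCN, rt
Reagents that add atoms: none
Why: Sonogashira coupling should succeed because the C4–O sulfonate of a 4-sulfonyloxy-2-pyrone behaves as a vinylogous acyl sulfonate and adds readily to zerovalent palladium, whereas the C5–Cl bond is inert and the hindered amine does not add to the pyrone.

Step 7
Reactants: 14 but-3-en-2-yl acetate (racemic)
Product: 16 1-oxopropan-2-yl acetate (2-acetoxypropanal; racemic), via ozonide 15 (not isolated)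
Conditions: O3, CH2Cl2, −78 °C; then Me2S, −78 °C → rt
Reagents that add atoms: ozone, [O-][O+]=O
Why: Ozonolysis of the terminal alkene with reductive work-up gives the α-acetoxy aldehyde directly, and its stereocentre is irrelevant because it becomes sp2 in the next step.

Step 8
Reactants: 16 1-oxopropan-2-yl acetate
Product: 17 (1Z)-1-{[tert-butyl(dimethyl)silyl]oxy}prop-1-en-2-yl acetate
Conditions: TBSOTf, Et3N, CH2Cl2, 0 °C
Reagents that add atoms: tert-butyldimethylsilyl trifluoromethanesulfonate, CC(C)(C)[Si](C)(C)OS(=O)(=O)C(F)(F)F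
Why: Soft enolisation of the aldehyde (silyl triflate and amine) can only engage the single α-hydrogen, and the Z enol silane with the two oxygens cis should predominate, as is usual for enol silanes of α-acyloxy aldehydes (cis effect of vicinal oxygens).

Step 9
Reactants: 13 3-acetyl-5-chloro-4-[(3E,5E,7S)-5,7-dimethylnona-3,5-dien-1-yn-1-yl]-2H-pyran-2-one; 17 (1Z)-1-{[tert-butyl(dimethyl)silyl]oxy}prop-1-en-2-yl acetate
Product: 18 4-acetyl-8-{[tert-butyl(dimethyl)silyl]oxy}-6-chloro-5-[(3E,5E,7S)-5,7-dimethylnona-3,5-dien-1-yn-1-yl]-7-methyl-3-oxo-2-oxabicyclo[2.2.2]oct-5-en-7-yl acetate (7-acetoxy and 8-silyloxy cis to each other and endo, that is syn to the chloroalkene bridge; absolute configuration as in the SMILES)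
Conditions: 17 (2 equiv), Cu(OTf)2 (10 mol %), 2,2'-(propane-2,2-diyl)bis[(4S)-4-tert-butyl-4,5-dihydro-1,3-oxazole] (11 mol %), 4 Å molecular sieves, CH2Cl2, −40 → −20 °C
Reagents that add atoms: none
Why: Chelation of the lactone and acetyl carbonyl oxygens of 13 to the divalent copper centre lowers the LUMO of the ring diene C6=C5–C4a=C8a, and the electron-rich alkene of 17 adds across C6 and C8a in a concerted, asynchronous inverse-electron-demand Diels–Alder reaction in which the C6–C7 bond leads; the closest known reaction type is the copper–bis(oxazoline)-catalysed cycloaddition of 3-carboalkoxy-2-pyrones with enol silanes and enol ethers. The two six-membered rings that close, the carbocycle C4a–C5–C6–C7–C8–C8a and the lactone ring C6–C7–C8–C8a–C1–O of the 2-oxabicyclo[2.2.2]octenone, both close in the same suprafacial [4π+2π] event. Regiochemistry is secured by polarisation and reinforced by sterics: the silyloxy donor on C8 makes the methyl- and acetoxy-bearing C7 the nucleophilic terminus (the acetoxy oxygen is a poor donor), C6 is the electrophilic δ-terminus of the chelated pyrone, and the reverse orientation would have to join the two fully substituted carbons C7 and C8a, while hetero-Diels–Alder addition through the acetyl oxygen and conjugate attack at C4a are blocked by the alkynyl group there. C7 and C8 take their cis oxygens from the Z geometry of 17 by suprafacial addition, and the endo orientation of both oxygen substituents towards the C4a=C5 bridge puts them on the face of the new carbocycle opposite to C1, that is cis to the acetyl group on C8a. The absolute configuration at C8a, and at C6 which is erased later, is fixed by the twofold-symmetric ligand, whose tert-butyl groups leave one face of the planar chelate open. The step thus needs regio-, endo- and face selectivity plus retention of the alkene geometry, the last resting on ring closure at C8 being faster than bond rotation, which the low temperature and the tight bidentate complex favour.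

Step 10
Reactants: 18 bridged lactone adduct
Product: 19 8-{[tert-butyl(dimethyl)silyl]oxy}-4-(1-{[tert-butyl(dimethyl)silyl]oxy}ethenyl)-6-chloro-5-[(3E,5E,7S)-5,7-dimethylnona-3,5-dien-1-yn-1-yl]-7-methyl-3-oxo-2-oxabicyclo[2.2.2]oct-5-en-7-yl acetate (configuration as in 18)
Conditions: TBSOTf, Et3N, CH2Cl2, 0 °C
Reagents that add atoms: tert-butyldimethylsilyl trifluoromethanesulfonate, CC(C)(C)[Si](C)(C)OS(=O)(=O)C(F)(F)F
Why: The acetyl methyl group is the only enolisable position next to the quaternary C8a, so silyl triflate and amine should mask the ketone as its enol silane and allow hydride to be used on the lactone without creating a second secondary alcohol.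

Step 11
Reactants: 19 enol silane of the bridged lactone
Product: 20 5-{[tert-butyl(dimethyl)silyl]oxy}-4-(1-{[tert-butyl(dimethyl)silyl]oxy}ethenyl)-2-chloro-3-[(3E,5E,7S)-5,7-dimethylnona-3,5-dien-1-yn-1-yl]-4-(hydroxymethyl)-6-methylcyclohex-2-ene-1,6-diol (in target numbering: C1 hydroxymethyl, C6–OH and C7–CH3 on one face; C7–OH, C8–OSi and the enol-silane arm on the other)
Conditions: LiAlH4, THF, −40 → 0 °C; aq. potassium sodium tartrate
Reagents that add atoms: none
Why: LiAlH4 reduces the bridged lactone to the C1 primary alcohol and the C6 allylic alcohol and cleaves the tertiary acetate, while the enol silane, the silyl ether, the vinyl chloride and the enyne are inert at low temperature and no stereocentre is touched.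

Step 12
Reactants: 20 triol
Product: 22 (7R,8R,8aS)-8-{[tert-butyl(dimethyl)silyl]oxy}-8a-(1-{[tert-butyl(dimethyl)silyl]oxy}ethenyl)-5-chloro-3-[(1E,3E,5S)-3,5-dimethylhepta-1,3-dien-1-yl]-7-hydroxy-7-methyl-1,7,8,8a-tetrahydro-6H-isochromen-6-one, via ynenone 21 (not isolated)
Conditions: MnO2, CH2Cl2, rt; filter; then DBU (0.2 equiv), CH2Cl2, 0 °C → rt
Reagents that add atoms: none
Why: MnO2 oxidises only the allylic C6 alcohol, which makes the alkyne terminus C3 the δ-position of a dienone, and base-catalysed 6-endo-dig oxa-Michael addition of the C1 hydroxyl then closes the pyran ring (the C7 hydroxyl would need a seven-membered ring and the C8 oxygen is silylated), protonation at C4 giving the conjugated dienone.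

Step 13
Reactants: 22 bis-silylated pyran
Product: 23 (7R,8R,8aS)-8a-acetyl-5-chloro-3-[(1E,3E,5S)-3,5-dimethylhepta-1,3-dien-1-yl]-7,8-dihydroxy-7-methyl-1,7,8,8a-tetrahydro-6H-isochromen-6-one
Conditions: HF·pyridine, pyridine, THF, 0 °C → rt
Reagents that add atoms: none
Why: Fluoride under mildly acidic buffering cleaves both Si–O bonds, the enol silane collapsing to the acetyl group and the silyl ether to the C8 hydroxyl, and it avoids the basic conditions under which the β-hydroxy ketone (C8–C8a) could undergo retro-aldol cleavage.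

Compound list
1 | (S)-2-methylbutan-1-ol | CC[C@H](C)CO | starting material
2 | 2-(triphenyl-λ5-phosphanylidene)propanal | CC(C=O)=P(c1ccccc1)(c1ccccc1)c1ccccc1 | starting material
3 | (S)-2-methylbutanal | CC[C@H](C)C=O | intermediate
4 | (2E,4S)-2,4-dimethylhex-2-enal | CC[C@H](C)/C=C(C)/C=O | intermediate
5 | diethyl [3-(trimethylsilyl)prop-2-yn-1-yl]phosphonate | CCOP(=O)(CC#C[Si](C)(C)C)OCC | starting material
6 | trimethyl[(3E,5E,7S)-5,7-dimethylnona-3,5-dien-1-yn-1-yl]silane | CC[C@H](C)/C=C(C)/C=C/C#C[Si](C)(C)C | intermediate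
7 | (3E,5E,7S)-5,7-dimethylnona-3,5-dien-1-yne | CC[C@H](C)/C=C(C)/C=C/C#C | intermediate
8 | ethyl 2-chloro-3-oxopropanoate | CCOC(=O)C(Cl)C=O | starting material
9 | 2,2,6-trimethyl-4H-1,3-dioxin-4-one | CC1=CC(=O)OC(C)(C)O1 | starting material
10 | ethyl (2E)-2-chloro-3-[(3-oxobutanoyl)oxy]prop-2-enoate (acyloxy group cis to the ester) | CCOC(=O)/C(Cl)=C\OC(=O)CC(C)=O | intermediate
11 | 3-acetyl-5-chloro-4-hydroxy-2H-pyran-2-one | CC(=O)C1=C(O)C(Cl)=COC1=O | intermediate
12 | 3-acetyl-5-chloro-2-oxo-2H-pyran-4-yl 4-methylbenzenesulfonate | CC(=O)C1=C(OS(=O)(=O)c2ccc(C)cc2)C(Cl)=COC1=O | intermediate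
13 | 3-acetyl-5-chloro-4-[(3E,5E,7S)-5,7-dimethylnona-3,5-dien-1-yn-1-yl]-2H-pyran-2-one | CC[C@H](C)/C=C(C)/C=C/C#CC1=C(C(C)=O)C(=O)OC=C1Cl | intermediate
14 | but-3-en-2-yl acetate (racemic) | CC(OC(C)=O)C=C | starting material
15 | 1-(1,2,4-trioxolan-3-yl)ethyl acetate (ozonide, mixture of diastereomers) | CC(OC(C)=O)C1OCOO1 | intermediate
16 | 1-oxopropan-2-yl acetate (racemic) | CC(OC(C)=O)C=O | intermediate
17 | (1Z)-1-{[tert-butyl(dimethyl)silyl]oxy}prop-1-en-2-yl acetate | CC(=O)O/C(C)=C\O[Si](C)(C)C(C)(C)C | intermediate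
18 | 4-acetyl-8-{[tert-butyl(dimethyl)silyl]oxy}-6-chloro-5-[(3E,5E,7S)-5,7-dimethylnona-3,5-dien-1-yn-1-yl]-7-methyl-3-oxo-2-oxabicyclo[2.2.2]oct-5-en-7-yl acetate (7-OAc and 8-OSi cis, endo) | CC(=O)[C@]12C(=O)O[C@H](C(Cl)=C1C#C/C=C/C(C)=C/[C@@H](C)CC)[C@](C)(OC(C)=O)[C@@H]2O[Si](C)(C)C(C)(C)C | intermediate
19 | 8-{[tert-butyl(dimethyl)silyl]oxy}-4-(1-{[tert-butyl(dimethyl)silyl]oxy}ethenyl)-6-chloro-5-[(3E,5E,7S)-5,7-dimethylnona-3,5-dien-1-yn-1-yl]-7-methyl-3-oxo-2-oxabicyclo[2.2.2]oct-5-en-7-yl acetate | C=C(O[Si](C)(C)C(C)(C)C)[C@]12C(=O)O[C@H](C(Cl)=C1C#C/C=C/C(C)=C/[C@@H](C)CC)[C@](C)(OC(C)=O)[C@@H]2O[Si](C)(C)C(C)(C)C | intermediate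
20 | 5-{[tert-butyl(dimethyl)silyl]oxy}-4-(1-{[tert-butyl(dimethyl)silyl]oxy}ethenyl)-2-chloro-3-[(3E,5E,7S)-5,7-dimethylnona-3,5-dien-1-yn-1-yl]-4-(hydroxymethyl)-6-methylcyclohex-2-ene-1,6-diol | C=C(O[Si](C)(C)C(C)(C)C)[C@]1(CO)C(C#C/C=C/C(C)=C/[C@@H](C)CC)=C(Cl)[C@@H](O)[C@](C)(O)[C@@H]1O[Si](C)(C)C(C)(C)C | intermediate
21 | 5-{[tert-butyl(dimethyl)silyl]oxy}-4-(1-{[tert-butyl(dimethyl)silyl]oxy}ethenyl)-2-chloro-3-[(3E,5E,7S)-5,7-dimethylnona-3,5-dien-1-yn-1-yl]-6-hydroxy-4-(hydroxymethyl)-6-methylcyclohex-2-en-1-one | C=C(O[Si](C)(C)C(C)(C)C)[C@]1(CO)C(C#C/C=C/C(C)=C/[C@@H](C)CC)=C(Cl)C(=O)[C@](C)(O)[C@@H]1O[Si](C)(C)C(C)(C)C | intermediate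
22 | (7R,8R,8aS)-8-{[tert-butyl(dimethyl)silyl]oxy}-8a-(1-{[tert-butyl(dimethyl)silyl]oxy}ethenyl)-5-chloro-3-[(1E,3E,5S)-3,5-dimethylhepta-1,3-dien-1-yl]-7-hydroxy-7-methyl-1,7,8,8a-tetrahydro-6H-isochromen-6-one | CC[C@H](C)/C=C(C)/C=C/C1=CC2=C(Cl)C(=O)[C@](C)(O)[C@H](O[Si](C)(C)C(C)(C)C)[C@@]2(C(=C)O[Si](C)(C)C(C)(C)C)CO1 | intermediate
23 | (7R,8R,8aS)-8a-acetyl-5-chloro-3-[(1E,3E,5S)-3,5-dimethylhepta-1,3-dien-1-yl]-7,8-dihydroxy-7-methyl-1,7,8,8a-tetrahydro-6H-isochromen-6-one | CC[C@H](C)/C=C(C)/C=C/C1=CC2=C(Cl)C(=O)[C@](C)(O)[C@H](O)[C@@]2(C(C)=O)CO1 | target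

Total step count: 13. Longest linear sequence: 9 steps (steps 1, 2, 3, 6, 9, 10, 11, 12, 13).

Steps most likely to fail

Step 9. The process at risk is erosion of the Z geometry of the enediol unit if the addition turns stepwise (a zwitterion that rotates before ring closure at C8), or sluggish attack of the acetoxy-bearing terminus on the fully substituted pyrone. The fallback sets out from 13 and comes back to the route at 23. The same copper–bis(oxazoline) catalyst is used with commercial 2,2-dimethyl-1,3-dioxole, a symmetrical, cyclic and strongly nucleophilic cis-enediol acetal for which neither regiochemistry nor alkene geometry is in question. It should give the endo acetonide adduct F1, which lacks the C7 methyl group. TBSOTf and Et3N give its enol silane F2, and LiAlH4 opens the lactone to the diol F3. MnO2 gives the ynenone F4 and catalytic DBU the pyran F5. The C6 ketone of F5 is then enolised towards C7 (KN(SiMe3)2, THF, −78 °C) and methylated with MeI to the C7-methyl acetonide F6. The five-membered acetonide can only stay cis-fused, so the methyl group has to enter on the face opposite to the C7 oxygen's ring, and the C8–O bond lies nearly orthogonal to the enolate π-system, which disfavours β-elimination. Aqueous acid (HCl, THF, water) then removes the acetonide and the enol silane to give 23.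

Step 4. The process at risk is capture of acetylketene at carbon instead of at the enol oxygen, or base-induced cleavage of the enol ester outrunning the Dieckmann closure. The fallback sets out from 9 and comes back at 11. The dienolate of 9 (LiN(iPr)2, THF, −78 °C) is formylated at its methyl group with ethyl formate to 2,2-dimethyl-6-(2-oxoethyl)-4H-1,3-dioxin-4-one F7. Heating in toluene expels acetone, and the acylketene is trapped by its own enol to give 4-hydroxy-2H-pyran-2-one F8. O-Acetylation followed by O-to-C acyl migration (AcOH, DCC, DMAP; Fries type) gives 3-acetyl-4-hydroxy-2H-pyran-2-one F9. N-Chlorosuccinimide in DMF then chlorinates C5, the only remaining nucleophilic ring position, to give 11.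

Step 12. The process at risk is oxidative cleavage of the free C6–C7 glycol by MnO2 in competition with allylic oxidation. The fallback sets out from 19 and comes back at 22. LiBH4 (THF, 0 °C) should reduce only the strained bridged lactone and leave the hindered tertiary acetate in place, giving the C7 acetate diol F10, in which no free vicinal diol is present. MnO2 then gives the ynenone acetate F11 and catalytic DBU the pyran acetate F12. Methanolysis of the activated α-keto tertiary acetate (K2CO3, MeOH, 0 °C) returns 22; partial loss of the enol silane at this point would be harmless because step 13 removes it anyway.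

Further compounds
F1 | step 9 | endo Diels–Alder adduct of 13 with 2,2-dimethyl-1,3-dioxole (analogue of 18 with H on C7 and the C7 and C8 oxygens joined as an acetonide) | CC(=O)[C@]12C(=O)O[C@H](C(Cl)=C1C#C/C=C/C(C)=C/[C@@H](C)CC)[C@@H]3OC(C)(C)O[C@H]23
F2 | step 9 | enol silane of F1 (acetyl group as 1-{[tert-butyl(dimethyl)silyl]oxy}ethenyl) | C=C(O[Si](C)(C)C(C)(C)C)[C@]12C(=O)O[C@H](C(Cl)=C1C#C/C=C/C(C)=C/[C@@H](C)CC)[C@@H]3OC(C)(C)O[C@H]23
F3 | step 9 | diol from hydride opening of F2 (acetonide analogue of 20 without the C7 methyl group) | C=C(O[Si](C)(C)C(C)(C)C)[C@]1(CO)C(C#C/C=C/C(C)=C/[C@@H](C)CC)=C(Cl)[C@@H](O)[C@@H]2OC(C)(C)O[C@H]12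
F4 | step 9 | ynenone from F3 (acetonide analogue of 21 without the C7 methyl group) | C=C(O[Si](C)(C)C(C)(C)C)[C@]1(CO)C(C#C/C=C/C(C)=C/[C@@H](C)CC)=C(Cl)C(=O)[C@@H]2OC(C)(C)O[C@H]12
F5 | step 9 | pyran from F4 (7,8-O-isopropylidene analogue of 22 with H on C7) | CC[C@H](C)/C=C(C)/C=C/C1=CC2=C(Cl)C(=O)[C@@H]3OC(C)(C)O[C@@H]3[C@@]2(C(=C)O[Si](C)(C)C(C)(C)C)CO1
F6 | step 9 | C7-methylated pyran (7,8-O-isopropylidene derivative of the target with the acetyl group as its tert-butyldimethylsilyl enol ether) | CC[C@H](C)/C=C(C)/C=C/C1=CC2=C(Cl)C(=O)[C@]3(C)OC(C)(C)O[C@@H]3[C@@]2(C(=C)O[Si](C)(C)C(C)(C)C)CO1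
F7 | step 4 | 2,2-dimethyl-6-(2-oxoethyl)-4H-1,3-dioxin-4-one | CC1(C)OC(=O)C=C(CC=O)O1
F8 | step 4 | 4-hydroxy-2H-pyran-2-one | OC1=CC(=O)OC=C1
F9 | step 4 | 3-acetyl-4-hydroxy-2H-pyran-2-one | CC(=O)C1=C(O)C=COC1=O
F10 | step 12 | C7 acetate of 20 (diol with the tertiary acetate retained) | C=C(O[Si](C)(C)C(C)(C)C)[C@]1(CO)C(C#C/C=C/C(C)=C/[C@@H](C)CC)=C(Cl)[C@@H](O)[C@](C)(OC(C)=O)[C@@H]1O[Si](C)(C)C(C)(C)C
F11 | step 12 | C7 acetate of 21 (ynenone) | C=C(O[Si](C)(C)C(C)(C)C)[C@]1(CO)C(C#C/C=C/C(C)=C/[C@@H](C)CC)=C(Cl)C(=O)[C@](C)(OC(C)=O)[C@@H]1O[Si](C)(C)C(C)(C)C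
F12 | step 12 | C7 acetate of 22 (pyran) | CC[C@H](C)/C=C(C)/C=C/C1=CC2=C(Cl)C(=O)[C@](C)(OC(C)=O)[C@H](O[Si](C)(C)C(C)(C)C)[C@@]2(C(=C)O[Si](C)(C)C(C)(C)C)CO1
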